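## Analysis of the target

The target (40) is a germacranolide. Its ten-membered carbocycle C1–C10 is fused through C6 (oxygen) and C7 (carbon) to an α-methylene-γ-butyrolactone (C11=C13, C12 carbonyl). The ring carries a secondary alcohol at C1, a ketone at C3, a cis epoxide over C4–C5 with the methyl C15 on quaternary C4, a tigloyloxy group at C8 and a methyl-bearing stereocentre at C10.

There are seven stereocentres (1R,4R,5R,6S,7R,8R,10S), five of them contiguous from C4 to C8. H6 and H7 are trans across the lactone. The C7 side chain is anti to the C8 oxygen, and the C6 and C8 oxygens are 1,3-anti. The epoxide oxygen lies on the same side as the C6 oxygen, and the C1 hydroxyl is anti to the C10 methyl.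

The sensitive groups are the Michael-accepting methylene lactone, the α,β-epoxy ketone, the C1/C3 β-hydroxy ketone (dehydration, retro-aldol) and the conjugated ester. The hard points are closure of a ten-membered ring against entropy and transannular strain, a cis epoxide that demands a Z C4=C5 olefin inside that ring, and two oxygens (C6, C8) that are both γ to C12.

The strategy rests on one feature. The C3 carbonyl lies between C2 and C4, so with C1=C2 and C4=C5 as olefins it is the central carbon of a cross-conjugated divinyl ketone and can be carbon monoxide inserted between two alkenyl termini. The two enones that result differ (E and α-unsubstituted against Z and α-methylated), so C1 can be oxygenated and C4–C5 epoxidised in turn.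

## Retrosynthetic reasoning

**Lactone (40 to 37, 36, 35).** The O6–C12 acyl bond is cut and C12 is lowered to the alcohol. A methylene lactone or acrylate would compete in every conjugate step and at palladium, whereas a 2-substituted allylic ether is inert. The forward reaction must oxidise only the allylic primary alcohol of triol 37 and let the C6 hydroxyl capture the aldehyde. The PMB group is removed first (35 to 36) and the silyl groups second (36 to 37), so that the C6 hydroxyl is free only when it is needed.

**Epoxide (35 to 34).** The C4–O and C5–O bonds are cut back to the Z-enone. This works because C4=C5 is conjugated to C3 and accepts a peroxide nucleophile. The forward step must keep C3 and C6 cis and add from the outer face of the ring.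

**C1 oxygen (34 to 33, 32, 31).** The C1–O bond is cut back to the E-enone of dienone 31. C1 is an unsubstituted β-carbon, so a boryl nucleophile adds there before it touches the hindered α-methyl Z-enone. Boronate 32 is oxidised with retention and the alcohol 33 is capped as 34 before base is used.

**Ring (31 to 30).** C2–C3 and C3–C4 are cut together and C3 leaves as a one-carbon carbonyl unit taken from the gas phase. C3 is the only ring atom that carries no substituent and is flanked by sp2 carbons on both sides. Every other ring bond lies next to a stereocentre. The gain is an open-chain precursor 30 whose four stereocentres can be set by acyclic control and whose two olefin geometries are fixed before the ring exists. The forward step must insert the carbonyl before the chain ends couple and must close the ring faster than chains combine.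

**Ester and C8 (30 to 27 + 28, 27 to 26).** The C8–O acyl bond is cut to alcohol 27 and tiglic acid 28. The C8–H bond is cut back to ketone 26, so that C8 is set by a reagent-controlled reduction late and needs no protecting group.

**C8–C9 (26 to 24 + 9, through 25).** C9 is an unfunctionalised methylene and C10 comes from the chiral pool, so this bond is made by acyl substitution of Weinreb amide 24 with Grignard reagent 25. The alkenylstannane must already be in 25, because no hydrostannylation is possible once the alkenyl iodide is present.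

**C6–C7 (24, 23, 22 to 16 + 20).** Drawn along C8–C7–C6–C5, the C6 hydroxyl and the C7 branch are syn, which is the Evans pattern, and the bond is cut to imide 16 and aldehyde 20. The Z-alkenyl iodide arrives intact in 20, so no iodination is needed after tin is on board. The β,γ-unsaturated acyl group of 16 delivers C11=C13 directly as the exocyclic olefin.

**Pieces.** Imide 16 comes from acid 13 and oxazolidinone 14; acid 13 from allylic chloride 11 through Grignard reagent 12; 11 from dichloride 10. Aldehyde 20 comes from alcohol 19, made from butynol 17 through alanate 18. Bromide 9 comes from alcohol 7 through mesylate 8; 7 from silyl ether 6, made from alkyne 4 and tin hydride 5; 4 from aldehyde 3, ester 2 and hydroxy ester 1.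

## Alternatives that were turned down

**Alternative 1: lactone annulation by carbenoid C–H insertion.**
- Disconnection: the C7–C11 bond of the lactone, on a ten-membered ring that is already complete, with C7 as a methylene.
- Forward step: Rh2(OAc)4 decomposes a diazo(phosphono)acetate ester on O6 and the C11 carbenoid inserts into one C7–H bond to give phosphono lactone A1. A Horner–Wadsworth–Emmons methylenation follows.
- For: the lactone and the methylene arrive last, so no C12 protecting group or oxidation is carried, and C7 need not be a preset branched stereocentre.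
- Against: the carbenoid has several choices. The two C7 hydrogens are diastereotopic (cis or trans fusion). The C5–H on the epoxide is also 1,5 to the carbenoid. C7–H is deactivated by the acyloxy group on C8. The epoxide oxygen, the C3 ketone and the tiglate offer ylide formation or cyclopropanation. The route also leaves ring formation itself unsolved.
- Comparison: Alternative 1 is stronger on the lactone endgame, which costs three steps in the chosen route. The chosen route offers a ring-forming step that also brings in C3, and fixes C7 by an auxiliary and not by selection among C–H bonds on a mobile medium ring.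

**Alternative 2: Grob fragmentation of a hydroxydecalin.**
- Disconnection: a transannular C1–C6 bond is added in the retrosynthetic direction, so the ring is hidden in a trans-fused bicycle.
- Forward step: KOtBu generates a C6 alkoxide that expels a C2 sulfonate as C1–C6 breaks, giving dienone A2 with an E C1=C2 olefin and the cis C4=C5 olefin untouched.
- For: the ring is unveiled without dilution, the anti-periplanar arrangement in a rigid bicycle translates cleanly into E geometry, and six-membered-ring stereocontrol is well understood.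
- Against: A2 has its oxygens in the wrong places. C6 is a ketone and must be reduced selectively on the macrocycle. C3 is a protected alcohol that must be oxidised. C1 still has to be oxygenated. The C8 silyl ether must be exchanged for tiglate. The C7 acetate arm must be lactonised and methylenated. Three stereocentres of the bicycle (C1, C2, C6) are built only to be destroyed, and the bicycle itself is a long linear construction.
- Comparison: Alternative 2 is stronger on the reliability of ring formation. The chosen route offers the C3 ketone in the right oxidation state from the ring-forming step, C6 already set, and a convergent assembly.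

**Alternative 3: anionic oxy-Cope ring expansion.**
- Disconnection: the C1–C10 bond, with a C3–C8 bond added so that the ring contracts to a cyclohexene carrying two alkenyl groups.
- Forward step: KH and 18-crown-6 form the C8 alkoxide, and a [3,3] shift joins C1 to C10 while C3–C8 breaks, giving ketone A3 with C3 masked as a methyl dienol ether.
- For: no dilution is needed, enolate formation makes the step irreversible, and C1 (with its oxygen) and C10 are set together in the ring-forming event.
- Against: the substrate needs two adjacent fully substituted carbons (C3, C8) with cis alkenyl groups of defined E and Z geometry. The C1/C10 outcome depends on chair against boat. A3 has a C8 ketone beside an epimerisable C7 and a β-silyloxy group at C6 under strongly basic conditions. C8 must then be reduced and acylated, and the two-carbon C7 arm oxidised, lactonised and methylenated.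
- Comparison: Alternative 3 is stronger at C1, where the chosen route needs a separate face-selective conjugate borylation. The chosen route offers a simple acyclic precursor made by auxiliary- and reagent-controlled steps, with C6 and C8 at their final oxidation level.

Key step: step 18

Assumption: locants C1–C15 follow germacrane numbering (ring C1–C10, lactone carbons C11–C13, C14 on C10, C15 on C4) and are used for ring compounds and, in the text, for open-chain compounds.

Remark: drawn along C8–C7–C6–C5 the C6 hydroxyl and the C7 branch are syn, so the C6–C7 union is an Evans syn aldol; the same relationship reads anti when the chain is drawn through C11.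

## Route

Step 1
Reactants: 1 methyl (S)-3-hydroxy-2-methylpropanoate
Product: 2 methyl (S)-3-[(tert-butyldimethylsilyl)oxy]-2-methylpropanoate
Conditions: TBSCl, imidazole, CH2Cl2, 0 °C to rt
Reagents that add atoms: tert-butyldimethylsilyl chloride, CC(C)(C)[Si](C)(C)Cl
Why: Imidazole-promoted silylation of the primary alcohol; the stereocentre is not touched.

Step 2
Reactants: 2 methyl (S)-3-[(tert-butyldimethylsilyl)oxy]-2-methylpropanoate
Product: 3 (S)-3-[(tert-butyldimethylsilyl)oxy]-2-methylpropanal
Conditions: iBu2AlH, CH2Cl2, −78 °C; aq. potassium sodium tartrate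
Reagents that add atoms: none
Why: Partial reduction of the ester through the aluminium hemiacetal, which is stable at −78 °C; the aldehyde is used cold and at once so that the α-stereocentre should hold.

Step 3
Reactants: 3 (S)-3-[(tert-butyldimethylsilyl)oxy]-2-methylpropanal
Product: 4 (R)-tert-butyldimethyl[(2-methylbut-3-yn-1-yl)oxy]silane
Conditions: dimethyl (1-diazo-2-oxopropyl)phosphonate, K2CO3, MeOH, 0 °C to rt
Reagents that add atoms: dimethyl (1-diazo-2-oxopropyl)phosphonate, COP(=O)(OC)C(=[N+]=[N-])C(C)=O
Why: Seyferth–Gilbert homologation in the Ohira–Bestmann variant makes the aldehyde carbon C1 and adds C2; carbonate at 0 °C should keep epimerisation of the future C10 low.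

Step 4
Reactants: 4 (R)-tert-butyldimethyl[(2-methylbut-3-yn-1-yl)oxy]silane, 5 tributyltin hydride
Product: 6 (R,E)-tert-butyldimethyl{[2-methyl-4-(tributylstannyl)but-3-en-1-yl]oxy}silane
Conditions: PdCl2(PPh3)2 (2 mol %), THF, 0 °C
Reagents that add atoms: none
Why: Palladium-catalysed syn hydrostannylation of a terminal alkyne; tin goes to the open terminus because the propargylic branch disfavours the internal isomer, which fixes the E geometry of C1=C2.

Step 5
Reactants: 6 (R,E)-tert-butyldimethyl{[2-methyl-4-(tributylstannyl)but-3-en-1-yl]oxy}silane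
Product: 7 (R,E)-2-methyl-4-(tributylstannyl)but-3-en-1-ol
Conditions: Bu4NF, THF, 0 °C to rt
Reagents that add atoms: none
Why: Fluoride desilylation; the alkenylstannane is inert to fluoride under these non-acidic conditions.

Step 6
Reactants: 7 (R,E)-2-methyl-4-(tributylstannyl)but-3-en-1-ol
Product: 9 (R,E)-(4-bromo-3-methylbut-1-en-1-yl)tributylstannane, via mesylate 8 (not isolated)
Conditions: MsCl, Et3N, THF, 0 °C; then LiBr, THF, rt to 45 °C
Reagents that add atoms: lithium bromide, [Li+].[Br-]
Why: Sulfonylation followed by SN2 displacement with bromide (Finkelstein type) at the primary carbon; no halogen electrophile is present that could cleave the C–Sn bond.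

Step 7
Reactants: 10 3-chloro-2-(chloromethyl)prop-1-ene
Product: 11 1-({[2-(chloromethyl)prop-2-en-1-yl]oxy}methyl)-4-methoxybenzene
Conditions: 4-methoxybenzyl alcohol, NaH, THF/DMF, 0 °C to rt (10 in threefold excess)
Reagents that add atoms: 4-methoxybenzyl alcohol, COc1ccc(CO)cc1
Why: Williamson ether synthesis on an allylic chloride; the excess of the dichloride suppresses the bis-ether.

Step 8
Reactants: 11 1-({[2-(chloromethyl)prop-2-en-1-yl]oxy}methyl)-4-methoxybenzene
Product: 13 3-{[(4-methoxybenzyl)oxy]methyl}but-3-enoic acid, via allylmagnesium chloride 12 (not isolated)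
Conditions: Mg, THF, 0 °C (slow addition); CO2, −78 °C to rt; cold 1 M HCl
Reagents that add atoms: carbon dioxide, O=C=O
Why: Grignard formation and carboxylation; both allyl termini give the same β,γ-unsaturated acid, and the carboxylate is protonated on oxygen so the olefin should stay out of conjugation.

Step 9
Reactants: 13 3-{[(4-methoxybenzyl)oxy]methyl}but-3-enoic acid, 14 (S)-4-benzyl-1,3-oxazolidin-2-one
Product: 16 (S)-4-benzyl-3-(3-{[(4-methoxybenzyl)oxy]methyl}but-3-enoyl)-1,3-oxazolidin-2-one, via mixed pivalic anhydride 15 (not isolated)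
Conditions: PivCl, Et3N, THF, −20 °C; then 14, LiCl, rt
Reagents that add atoms: none
Why: N-acylation of the oxazolidinone through the mixed anhydride under the lithium chloride and triethylamine protocol, which is mild enough to leave the double bond β,γ.

Step 10
Reactants: 17 but-2-yn-1-ol
Product: 19 (Z)-3-iodobut-2-en-1-ol, via cyclic vinylalanate 18 (not isolated)
Conditions: NaAlH2(OCH2CH2OMe)2, THF, 0 °C to rt; then iodine, THF, −78 °C
Reagents that add atoms: iodine, [I][I]
Why: Hydroxyl-directed trans-hydroalumination puts aluminium on the methyl-bearing carbon, cis to the carbinol carbon in a five-membered alanate; iodinolysis with retention gives the Z iodide (future C4–C6 with C15).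

Step 11
Reactants: 19 (Z)-3-iodobut-2-en-1-ol
Product: 20 (Z)-3-iodobut-2-enal
Conditions: MnO2, CH2Cl2, rt, dark
Reagents that add atoms: none
Why: Neutral allylic oxidation that should retain the Z geometry; the aldehyde is used at once.

Step 12
Reactants: 16 (S)-4-benzyl-3-(3-{[(4-methoxybenzyl)oxy]methyl}but-3-enoyl)-1,3-oxazolidin-2-one, 20 (Z)-3-iodobut-2-enal
Product: 22 (S)-4-benzyl-3-[(2S,3S,4Z)-3-hydroxy-5-iodo-2-{3-[(4-methoxybenzyl)oxy]prop-1-en-2-yl}hex-4-enoyl]-1,3-oxazolidin-2-one, via Z-boron enolate 21 (not isolated)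
Conditions: Bu2BOTf, Et3N, CH2Cl2, −78 to 0 °C; then 20, −78 to −20 °C; pH 7 buffer, MeOH, H2O2, 0 °C
Reagents that add atoms: none
Why: Evans syn aldol; the Z boron dienolate reacts at its α-carbon (C7) through a closed Zimmerman–Traxler chair, and the benzyl group of the auxiliary shields one enolate face, which sets C7 and C6 together.

Step 13
Reactants: 22 (S)-4-benzyl-3-[(2S,3S,4Z)-3-hydroxy-5-iodo-2-{3-[(4-methoxybenzyl)oxy]prop-1-en-2-yl}hex-4-enoyl]-1,3-oxazolidin-2-one
Product: 23 (2S,3S,4Z)-3-hydroxy-5-iodo-N-methoxy-2-{3-[(4-methoxybenzyl)oxy]prop-1-en-2-yl}-N-methylhex-4-enamide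
Conditions: MeNH(OMe)·HCl, AlMe3, CH2Cl2, −20 to 0 °C; aq. potassium sodium tartrate
Reagents that add atoms: N,O-dimethylhydroxylamine hydrochloride, CNOC.Cl
Why: Aluminium amide transamidation to the Weinreb amide, assisted by the free β-hydroxyl; the conditions are not basic, so the doubly activated C7–H should not epimerise.

Step 14
Reactants: 23 (2S,3S,4Z)-3-hydroxy-5-iodo-N-methoxy-2-{3-[(4-methoxybenzyl)oxy]prop-1-en-2-yl}-N-methylhex-4-enamide
Product: 24 (2S,3S,4Z)-3-[(tert-butyldimethylsilyl)oxy]-5-iodo-N-methoxy-2-{3-[(4-methoxybenzyl)oxy]prop-1-en-2-yl}-N-methylhex-4-enamide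
Conditions: TBSOTf, 2,6-lutidine, CH2Cl2, −78 to 0 °C
Reagents that add atoms: tert-butyldimethylsilyl trifluoromethanesulfonate, CC(C)(C)[Si](C)(C)OS(=O)(=O)C(F)(F)F
Why: Silyl triflate silylation of the hindered allylic alcohol; this caps O6 so that it cannot intercept the acylpalladium later.

Step 15
Reactants: 9 (R,E)-(4-bromo-3-methylbut-1-en-1-yl)tributylstannane, 24 (2S,3S,4Z)-3-[(tert-butyldimethylsilyl)oxy]-5-iodo-N-methoxy-2-{3-[(4-methoxybenzyl)oxy]prop-1-en-2-yl}-N-methylhex-4-enamide
Product: 26 (1E,3S,6S,7S,8Z)-7-[(tert-butyldimethylsilyl)oxy]-9-iodo-6-{3-[(4-methoxybenzyl)oxy]prop-1-en-2-yl}-3-methyl-1-(tributylstannyl)deca-1,8-dien-5-one, via Grignard reagent 25 (not isolated)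
Conditions: 9, Mg, THF, rt (25 decanted from excess Mg); then 24, THF, 0 °C; aq. NH4Cl
Reagents that add atoms: none
Why: Grignard addition to a Weinreb amide forms C8–C9; the magnesium chelate of the tetrahedral intermediate prevents over-addition and keeps the C7–H unexposed until the quench, and an alkylmagnesium reagent should not exchange with the alkenyl iodide at 0 °C.

Step 16
Reactants: 26 (1E,3S,6S,7S,8Z)-7-[(tert-butyldimethylsilyl)oxy]-9-iodo-6-{3-[(4-methoxybenzyl)oxy]prop-1-en-2-yl}-3-methyl-1-(tributylstannyl)deca-1,8-dien-5-one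
Product: 27 (1E,3S,5R,6R,7S,8Z)-7-[(tert-butyldimethylsilyl)oxy]-9-iodo-6-{3-[(4-methoxybenzyl)oxy]prop-1-en-2-yl}-3-methyl-1-(tributylstannyl)deca-1,8-dien-5-ol
Conditions: (S)-2-methyl-CBS-oxazaborolidine (0.5 equiv), catecholborane, toluene, −78 to −40 °C
Reagents that add atoms: none
Why: Corey–Bakshi–Shibata reduction; the branched C7 arm acts as the large group against the C9 methylene, so the (S)-catalyst should deliver hydride to the face that gives 8R, and the Felkin–Anh preference of C7 (C6 branch anti to hydride) points the same way; catecholborane leaves the olefins and the stannane alone at this temperature.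

Step 17
Reactants: 27 (1E,3S,5R,6R,7S,8Z)-7-[(tert-butyldimethylsilyl)oxy]-9-iodo-6-{3-[(4-methoxybenzyl)oxy]prop-1-en-2-yl}-3-methyl-1-(tributylstannyl)deca-1,8-dien-5-ol, 28 tiglic acid
Product: 30 (1E,3S,5R,6R,7S,8Z)-7-[(tert-butyldimethylsilyl)oxy]-9-iodo-6-{3-[(4-methoxybenzyl)oxy]prop-1-en-2-yl}-3-methyl-1-(tributylstannyl)deca-1,8-dien-5-yl (E)-2-methylbut-2-enoate, via mixed Yamaguchi anhydride 29 (not isolated)
Conditions: 28, 2,4,6-trichlorobenzoyl chloride, Et3N, toluene, rt; then 27, DMAP, rt
Reagents that add atoms: none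
Why: Yamaguchi esterification; DMAP transfers the tigloyl group from the mixed anhydride to the hindered C8 hydroxyl without touching the E geometry of the acid.

Step 18
Reactants: 30 (1E,3S,5R,6R,7S,8Z)-7-[(tert-butyldimethylsilyl)oxy]-9-iodo-6-{3-[(4-methoxybenzyl)oxy]prop-1-en-2-yl}-3-methyl-1-(tributylstannyl)deca-1,8-dien-5-yl (E)-2-methylbut-2-enoate
Product: 31 (1E,4Z,6R,7R,8R,10S)-6-[(tert-butyldimethylsilyl)oxy]-7-{3-[(4-methoxybenzyl)oxy]prop-1-en-2-yl}-4,10-dimethyl-3-oxocyclodeca-1,4-dien-8-yl (E)-2-methylbut-2-enoate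
Conditions: Pd(PPh3)4 (15 mol %), CO (3 atm), THF/DMF, 55 °C, 30 added by syringe pump to a final 1 mM
Reagents that add atoms: carbon monoxide, [C-]#[O+]
Why: Carbonylative Stille coupling, run intramolecularly. Zerovalent palladium inserts into the C4–I bond with retention of the Z geometry, CO coordinates and migrates to give the C3 acylpalladium iodide, the E-alkenylstannane at C2 transmetalates with retention, and reductive elimination forms C2–C3. The closest known reaction type is the carbonylative cross-coupling of alkenyl iodides or triflates with alkenylstannanes, which has been used intramolecularly to close macrocyclic divinyl ketones. The single ring is closed end to end: both termini meet on one metal centre in an eleven-membered acyl(alkenyl)palladacycle, which contracts to the ten-membered ketone on reductive elimination. No stereocentre is formed; C6, C7, C8 and C10 are spectators and both olefin geometries follow from stereoretentive elementary steps. Three selectivities are needed: CO insertion before transmetalation, secured by CO pressure and by the strain of the nine-membered E,Z-diene that direct coupling would have to form; ring closure over oligomerisation, secured by slow addition to high dilution and by the sp2 atoms and the C6–C8 branching that shorten and preorganise the tether; and survival of the Z-enone, helped by the moderate temperature. All hydroxyl groups are capped, so the acylpalladium cannot be diverted into a lactone.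

Step 19
Reactants: 31 (1E,4Z,6R,7R,8R,10S)-6-[(tert-butyldimethylsilyl)oxy]-7-{3-[(4-methoxybenzyl)oxy]prop-1-en-2-yl}-4,10-dimethyl-3-oxocyclodeca-1,4-dien-8-yl (E)-2-methylbut-2-enoate
Product: 33 (1R,4Z,6R,7R,8R,10S)-6-[(tert-butyldimethylsilyl)oxy]-1-hydroxy-7-{3-[(4-methoxybenzyl)oxy]prop-1-en-2-yl}-4,10-dimethyl-3-oxocyclodec-4-en-8-yl (E)-2-methylbut-2-enoate, via C1 pinacol boronate 32 (not isolated)
Conditions: CuCl (10 mol %), NaOtBu (15 mol %), (S)-1-[(R_p)-2-(diphenylphosphino)ferrocenyl]ethyldicyclohexylphosphine (12 mol %), B2pin2 (1.1 equiv), MeOH (2 equiv), THF, 0 °C to rt; then NaBO3·4H2O, THF/H2O, rt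
Reagents that add atoms: sodium perborate, [Na+].[O-]OB=O
Why: Copper-catalysed conjugate borylation (1,4-addition of a boryl–copper species, protonation of the copper enolate by methanol) followed by stereoretentive C–B oxidation; the E-enone with its unsubstituted β-carbon C1 should react before the α-methyl Z-enone or the tiglate. The chiral ligand is chosen to add boron to the outer face of C1 anti to the C10 methyl, which gives 1R; its antipode is used if the ring proves mismatched.

Step 20
Reactants: 33 (1R,4Z,6R,7R,8R,10S)-6-[(tert-butyldimethylsilyl)oxy]-1-hydroxy-7-{3-[(4-methoxybenzyl)oxy]prop-1-en-2-yl}-4,10-dimethyl-3-oxocyclodec-4-en-8-yl (E)-2-methylbut-2-enoate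
Product: 34 (1R,4Z,6R,7R,8R,10S)-6-[(tert-butyldimethylsilyl)oxy]-7-{3-[(4-methoxybenzyl)oxy]prop-1-en-2-yl}-4,10-dimethyl-3-oxo-1-[(triethylsilyl)oxy]cyclodec-4-en-8-yl (E)-2-methylbut-2-enoate
Conditions: TESOTf, 2,6-lutidine, CH2Cl2, −78 °C
Reagents that add atoms: triethylsilyl trifluoromethanesulfonate, CC[Si](CC)(CC)OS(=O)(=O)C(F)(F)F
Why: Silylation under non-basic conditions protects the β-hydroxy ketone against retro-aldol cleavage and dehydration in the basic step that follows.

Step 21
Reactants: 34 (1R,4Z,6R,7R,8R,10S)-6-[(tert-butyldimethylsilyl)oxy]-7-{3-[(4-methoxybenzyl)oxy]prop-1-en-2-yl}-4,10-dimethyl-3-oxo-1-[(triethylsilyl)oxy]cyclodec-4-en-8-yl (E)-2-methylbut-2-enoate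
Product: 35 (1R,4R,5R,6S,7R,8R,10S)-6-[(tert-butyldimethylsilyl)oxy]-4,5-epoxy-7-{3-[(4-methoxybenzyl)oxy]prop-1-en-2-yl}-4,10-dimethyl-3-oxo-1-[(triethylsilyl)oxy]cyclodecan-8-yl (E)-2-methylbut-2-enoate
Conditions: tBuOOH, BnMe3NOH (cat.), THF, 0 °C
Reagents that add atoms: tert-butyl hydroperoxide, CC(C)(C)OO
Why: Weitz–Scheffer nucleophilic epoxidation; with C6–H eclipsing the olefin the ring bond to C7 points inward, so the peroxide anion should add to C5 from the outer face, which is the face of the C6 silyloxy group. Ring closure of the enolate onto oxygen inside the ring should be faster than rotation about C4–C5, which keeps C3 and C6 cis and gives the 4R,5R epoxide; the anhydrous medium spares the tiglate.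

Step 22
Reactants: 35 (1R,4R,5R,6S,7R,8R,10S)-6-[(tert-butyldimethylsilyl)oxy]-4,5-epoxy-7-{3-[(4-methoxybenzyl)oxy]prop-1-en-2-yl}-4,10-dimethyl-3-oxo-1-[(triethylsilyl)oxy]cyclodecan-8-yl (E)-2-methylbut-2-enoate
Product: 36 (1R,4R,5R,6S,7R,8R,10S)-6-[(tert-butyldimethylsilyl)oxy]-4,5-epoxy-7-(3-hydroxyprop-1-en-2-yl)-4,10-dimethyl-3-oxo-1-[(triethylsilyl)oxy]cyclodecan-8-yl (E)-2-methylbut-2-enoate
Conditions: DDQ, CH2Cl2/pH 7 buffer, 0 °C
Reagents that add atoms: none
Why: Oxidative cleavage of the 4-methoxybenzyl ether (hydride abstraction, hydrolysis of the oxocarbenium ion); O6 is still silylated, so no cyclic acetal can form, and the buffer protects the epoxide and the silyl ethers.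

Step 23
Reactants: 36 (1R,4R,5R,6S,7R,8R,10S)-6-[(tert-butyldimethylsilyl)oxy]-4,5-epoxy-7-(3-hydroxyprop-1-en-2-yl)-4,10-dimethyl-3-oxo-1-[(triethylsilyl)oxy]cyclodecan-8-yl (E)-2-methylbut-2-enoate
Product: 37 (1R,4R,5R,6S,7S,8R,10S)-4,5-epoxy-1,6-dihydroxy-7-(3-hydroxyprop-1-en-2-yl)-4,10-dimethyl-3-oxocyclodecan-8-yl (E)-2-methylbut-2-enoate
Conditions: HF·pyridine, pyridine, THF, 0 °C to rt
Reagents that add atoms: none
Why: Fluoride-mediated cleavage of both silyl ethers, buffered with pyridine so that the epoxy ketone and the β-hydroxy ketone should survive; the C7 descriptor changes only because the priorities change.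

Step 24
Reactants: 37 (1R,4R,5R,6S,7S,8R,10S)-4,5-epoxy-1,6-dihydroxy-7-(3-hydroxyprop-1-en-2-yl)-4,10-dimethyl-3-oxocyclodecan-8-yl (E)-2-methylbut-2-enoate
Product: 40 target, via hydroxy enal 38 (not isolated), via lactol 39 (not isolated)
Conditions: MnO2 (excess), CH2Cl2, rt
Reagents that add atoms: none
Why: Oxidative lactonisation; MnO2 oxidises only the allylic primary alcohol, the C6 hydroxyl traps the enal as the five-membered lactol, and the lactol is oxidised on to the lactone. The C1 alcohol is secondary and not allylic and should be left alone.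

## Compound list

1 | methyl (S)-3-hydroxy-2-methylpropanoate | C[C@@H](CO)C(=O)OC | starting material
2 | methyl (S)-3-[(tert-butyldimethylsilyl)oxy]-2-methylpropanoate | CC(C)(C)[Si](C)(C)OC[C@H](C)C(=O)OC | intermediate
3 | (S)-3-[(tert-butyldimethylsilyl)oxy]-2-methylpropanal | CC(C)(C)[Si](C)(C)OC[C@H](C)C=O | intermediate
4 | (R)-tert-butyldimethyl[(2-methylbut-3-yn-1-yl)oxy]silane | CC(C)(C)[Si](C)(C)OC[C@H](C)C#C | intermediate
5 | tributyltin hydride | CCCC[SnH](CCCC)CCCC | starting material
6 | (R,E)-tert-butyldimethyl{[2-methyl-4-(tributylstannyl)but-3-en-1-yl]oxy}silane | CC(C)(C)[Si](C)(C)OC[C@H](C)/C=C/[Sn](CCCC)(CCCC)CCCC | intermediate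
7 | (R,E)-2-methyl-4-(tributylstannyl)but-3-en-1-ol | OC[C@H](C)/C=C/[Sn](CCCC)(CCCC)CCCC | intermediate
8 | (R,E)-2-methyl-4-(tributylstannyl)but-3-en-1-yl methanesulfonate | CS(=O)(=O)OC[C@H](C)/C=C/[Sn](CCCC)(CCCC)CCCC | intermediate
9 | (R,E)-(4-bromo-3-methylbut-1-en-1-yl)tributylstannane | BrC[C@H](C)/C=C/[Sn](CCCC)(CCCC)CCCC | intermediate
10 | 3-chloro-2-(chloromethyl)prop-1-ene | C=C(CCl)CCl | starting material
11 | 1-({[2-(chloromethyl)prop-2-en-1-yl]oxy}methyl)-4-methoxybenzene | C=C(CCl)COCc1ccc(OC)cc1 | intermediate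
12 | {2-[(4-methoxybenzyloxy)methyl]prop-2-en-1-yl}magnesium chloride | C=C(C[Mg]Cl)COCc1ccc(OC)cc1 | intermediate
13 | 3-{[(4-methoxybenzyl)oxy]methyl}but-3-enoic acid | C=C(CC(=O)O)COCc1ccc(OC)cc1 | intermediate
14 | (S)-4-benzyl-1,3-oxazolidin-2-one | O=C1OC[C@H](Cc2ccccc2)N1 | starting material
15 | 3-{[(4-methoxybenzyl)oxy]methyl}but-3-enoic pivalic anhydride | C=C(CC(=O)OC(=O)C(C)(C)C)COCc1ccc(OC)cc1 | intermediate
16 | (S)-4-benzyl-3-(3-{[(4-methoxybenzyl)oxy]methyl}but-3-enoyl)-1,3-oxazolidin-2-one | C=C(CC(=O)N1[C@@H](Cc2ccccc2)COC1=O)COCc3ccc(OC)cc3 | intermediate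
17 | but-2-yn-1-ol | CC#CCO | starting material
18 | sodium 2,2-bis(2-methoxyethoxy)-3-methyl-2,5-dihydro-1,2-oxaluminol-2-uide (cyclic Z-vinylalanate) | CC1=CCO[Al-]1(OCCOC)OCCOC.[Na+] | intermediate
19 | (Z)-3-iodobut-2-en-1-ol | C/C(I)=C/CO | intermediate
20 | (Z)-3-iodobut-2-enal | C/C(I)=C/C=O | intermediate
21 | dibutylboron (Z)-enolate of imide 16 | C=C(COCc3ccc(OC)cc3)/C=C(\OB(CCCC)CCCC)N1[C@@H](Cc2ccccc2)COC1=O | intermediate
22 | (S)-4-benzyl-3-[(2S,3S,4Z)-3-hydroxy-5-iodo-2-{3-[(4-methoxybenzyl)oxy]prop-1-en-2-yl}hex-4-enoyl]-1,3-oxazolidin-2-one | O=C1OC[C@H](Cc2ccccc2)N1C(=O)[C@@H](C(=C)COCc3ccc(OC)cc3)[C@H](O)/C=C(/C)I | intermediate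
23 | (2S,3S,4Z)-3-hydroxy-5-iodo-N-methoxy-2-{3-[(4-methoxybenzyl)oxy]prop-1-en-2-yl}-N-methylhex-4-enamide | CON(C)C(=O)[C@@H](C(=C)COCc1ccc(OC)cc1)[C@H](O)/C=C(/C)I | intermediate
24 | (2S,3S,4Z)-3-[(tert-butyldimethylsilyl)oxy]-5-iodo-N-methoxy-2-{3-[(4-methoxybenzyl)oxy]prop-1-en-2-yl}-N-methylhex-4-enamide | CON(C)C(=O)[C@@H](C(=C)COCc1ccc(OC)cc1)[C@H](O[Si](C)(C)C(C)(C)C)/C=C(/C)I | intermediate
25 | [(R,E)-2-methyl-4-(tributylstannyl)but-3-en-1-yl]magnesium bromide | Br[Mg]C[C@H](C)/C=C/[Sn](CCCC)(CCCC)CCCC | intermediate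
26 | (1E,3S,6S,7S,8Z)-7-[(tert-butyldimethylsilyl)oxy]-9-iodo-6-{3-[(4-methoxybenzyl)oxy]prop-1-en-2-yl}-3-methyl-1-(tributylstannyl)deca-1,8-dien-5-one | C=C(COCc1ccc(OC)cc1)[C@@H]([C@H](O[Si](C)(C)C(C)(C)C)/C=C(/C)I)C(=O)C[C@H](C)/C=C/[Sn](CCCC)(CCCC)CCCC | intermediate
27 | (1E,3S,5R,6R,7S,8Z)-7-[(tert-butyldimethylsilyl)oxy]-9-iodo-6-{3-[(4-methoxybenzyl)oxy]prop-1-en-2-yl}-3-methyl-1-(tributylstannyl)deca-1,8-dien-5-ol | C=C(COCc1ccc(OC)cc1)[C@@H]([C@H](O[Si](C)(C)C(C)(C)C)/C=C(/C)I)[C@H](O)C[C@H](C)/C=C/[Sn](CCCC)(CCCC)CCCC | intermediate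
28 | tiglic acid, (E)-2-methylbut-2-enoic acid | C/C=C(\C)C(=O)O | starting material
29 | (E)-2-methylbut-2-enoic 2,4,6-trichlorobenzoic anhydride | C/C=C(\C)C(=O)OC(=O)c1c(Cl)cc(Cl)cc1Cl | intermediate
30 | (1E,3S,5R,6R,7S,8Z)-7-[(tert-butyldimethylsilyl)oxy]-9-iodo-6-{3-[(4-methoxybenzyl)oxy]prop-1-en-2-yl}-3-methyl-1-(tributylstannyl)deca-1,8-dien-5-yl (E)-2-methylbut-2-enoate (seco precursor; germacrane locants 6S,7R,8R,10S) | C=C(COCc1ccc(OC)cc1)[C@@H]([C@H](O[Si](C)(C)C(C)(C)C)/C=C(/C)I)[C@H](OC(=O)/C(C)=C/C)C[C@H](C)/C=C/[Sn](CCCC)(CCCC)CCCC | intermediate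
31 | (1E,4Z,6R,7R,8R,10S)-6-[(tert-butyldimethylsilyl)oxy]-7-{3-[(4-methoxybenzyl)oxy]prop-1-en-2-yl}-4,10-dimethyl-3-oxocyclodeca-1,4-dien-8-yl (E)-2-methylbut-2-enoate | C=C(COCc1ccc(OC)cc1)[C@@H]1[C@H](OC(=O)/C(C)=C/C)C[C@H](C)/C=C/C(=O)/C(C)=C\[C@H]1O[Si](C)(C)C(C)(C)C | intermediate
32 | (1R,4Z,6R,7R,8R,10S)-6-[(tert-butyldimethylsilyl)oxy]-7-{3-[(4-methoxybenzyl)oxy]prop-1-en-2-yl}-4,10-dimethyl-3-oxo-1-(4,4,5,5-tetramethyl-1,3,2-dioxaborolan-2-yl)cyclodec-4-en-8-yl (E)-2-methylbut-2-enoate | C=C(COCc1ccc(OC)cc1)[C@@H]1[C@H](OC(=O)/C(C)=C/C)C[C@H](C)[C@H](B2OC(C)(C)C(C)(C)O2)CC(=O)/C(C)=C\[C@H]1O[Si](C)(C)C(C)(C)C | intermediate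
33 | (1R,4Z,6R,7R,8R,10S)-6-[(tert-butyldimethylsilyl)oxy]-1-hydroxy-7-{3-[(4-methoxybenzyl)oxy]prop-1-en-2-yl}-4,10-dimethyl-3-oxocyclodec-4-en-8-yl (E)-2-methylbut-2-enoate | C=C(COCc1ccc(OC)cc1)[C@@H]1[C@H](OC(=O)/C(C)=C/C)C[C@H](C)[C@H](O)CC(=O)/C(C)=C\[C@H]1O[Si](C)(C)C(C)(C)C | intermediate
34 | (1R,4Z,6R,7R,8R,10S)-6-[(tert-butyldimethylsilyl)oxy]-7-{3-[(4-methoxybenzyl)oxy]prop-1-en-2-yl}-4,10-dimethyl-3-oxo-1-[(triethylsilyl)oxy]cyclodec-4-en-8-yl (E)-2-methylbut-2-enoate | C=C(COCc1ccc(OC)cc1)[C@@H]1[C@H](OC(=O)/C(C)=C/C)C[C@H](C)[C@H](O[Si](CC)(CC)CC)CC(=O)/C(C)=C\[C@H]1O[Si](C)(C)C(C)(C)C | intermediate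
35 | (1R,4R,5R,6S,7R,8R,10S)-6-[(tert-butyldimethylsilyl)oxy]-4,5-epoxy-7-{3-[(4-methoxybenzyl)oxy]prop-1-en-2-yl}-4,10-dimethyl-3-oxo-1-[(triethylsilyl)oxy]cyclodecan-8-yl (E)-2-methylbut-2-enoate | C=C(COCc1ccc(OC)cc1)[C@@H]1[C@H](OC(=O)/C(C)=C/C)C[C@H](C)[C@H](O[Si](CC)(CC)CC)CC(=O)[C@]2(C)O[C@@H]2[C@H]1O[Si](C)(C)C(C)(C)C | intermediate
36 | (1R,4R,5R,6S,7R,8R,10S)-6-[(tert-butyldimethylsilyl)oxy]-4,5-epoxy-7-(3-hydroxyprop-1-en-2-yl)-4,10-dimethyl-3-oxo-1-[(triethylsilyl)oxy]cyclodecan-8-yl (E)-2-methylbut-2-enoate | C=C(CO)[C@@H]1[C@H](OC(=O)/C(C)=C/C)C[C@H](C)[C@H](O[Si](CC)(CC)CC)CC(=O)[C@]2(C)O[C@@H]2[C@H]1O[Si](C)(C)C(C)(C)C | intermediate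
37 | (1R,4R,5R,6S,7S,8R,10S)-4,5-epoxy-1,6-dihydroxy-7-(3-hydroxyprop-1-en-2-yl)-4,10-dimethyl-3-oxocyclodecan-8-yl (E)-2-methylbut-2-enoate | C=C(CO)[C@@H]1[C@H](OC(=O)/C(C)=C/C)C[C@H](C)[C@H](O)CC(=O)[C@]2(C)O[C@@H]2[C@H]1O | intermediate
38 | (1R,4R,5R,6S,7S,8R,10S)-4,5-epoxy-1,6-dihydroxy-4,10-dimethyl-3-oxo-7-(3-oxoprop-1-en-2-yl)cyclodecan-8-yl (E)-2-methylbut-2-enoate | C=C(C=O)[C@@H]1[C@H](OC(=O)/C(C)=C/C)C[C@H](C)[C@H](O)CC(=O)[C@]2(C)O[C@@H]2[C@H]1O | intermediate
39 | C12 lactol of the target (both C12 epimers) | C=C1C(O)O[C@H]2[C@H]1[C@H](OC(=O)/C(C)=C/C)C[C@H](C)[C@H](O)CC(=O)[C@]1(C)O[C@H]21 | intermediate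
40 | target (1R,4R,5R,6S,7R,8R,10S) | C=C1C(=O)O[C@H]2[C@H]1[C@H](OC(=O)/C(C)=C/C)C[C@H](C)[C@H](O)CC(=O)[C@]1(C)O[C@H]21 | target

## Step count and least certain steps

Total step count: 24. Longest linear sequence: 16 steps (from 1 through steps 1–6 and 15–24; the branch from 10 through steps 7–9 and 12–24 is equally long).

**Step 18 (key step).** The most likely failure is chain-to-chain coupling that outruns ring closure, because transannular strain slows intramolecular transmetalation at the acylpalladium. Isomerisation of the Z-enone by reversible phosphine addition is the second concern. The fallback separates carbonyl insertion from ring closure. From 30, thiocarbonylation (EtSH, CO 1 atm, Pd(PPh3)4, Et3N, THF) would intercept the acylpalladium between molecules and give the S-ethyl (Z)-enethioate F1. F1 would then be cyclised without CO and under neutral conditions by the copper-mediated, palladium-catalysed thioester–stannane ketone coupling (Pd2(dba)3, tri(2-furyl)phosphine, CuO2PPh2, THF, high dilution), which returns to 31.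

**Step 21.** Three processes threaten it: rotation about C4–C5 in the β-peroxy enolate before ring closure (loss of the cis relationship), addition from the inner face, and base-induced β-elimination of the C1 silyloxy group. The fallback takes the olefin out of conjugation and uses a stereospecific, hydroxyl-directed epoxidation. From 34, 1,2-reduction with (S)-2-methyl-CBS-oxazaborolidine and catecholborane would give the (3R)-allylic alcohol F2, whose hydroxyl lies on the outer face. VO(acac)2 and tBuOOH would deliver oxygen syn to that hydroxyl with retention of olefin geometry to give the epoxy alcohol F3. Dess–Martin periodinane would restore the C3 ketone and rejoin the route at 35.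

**Step 19.** Facial selectivity at C1 may be poor if the ligand and the ring conformation are mismatched, and boron may also add to C5. The fallback is epoxidation followed by reductive opening. From 31, tBuOOH with catalytic BnMe3NOH would epoxidise only the more reactive E-enone from the outer face to give the (1S,2R)-1,2-epoxy ketone F4. Na[PhSeB(OEt)3] (from PhSeSePh and NaBH4 in EtOH, with AcOH) would cleave the C2–O bond and give 33.

**Step 15.** The Grignard reagent may deprotonate C7 (α to the amide and allylic) or add too slowly to the hindered amide. The fallback moves to the aldehyde oxidation level. From 24, iBu2AlH at −78 °C would give the aldehyde F5. Addition of 25 at −78 °C would give the C8 carbinol F6 as a mixture of epimers, and Dess–Martin periodinane would converge both on 26.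

**Step 16.** Diastereoselection may be low if the catalyst and the intrinsic bias of C7 oppose each other. The fallback uses the matched case and inverts during esterification. From 26, the (R)-catalyst would give the (8S)-alcohol F7 (deca numbering 5S). Mitsunobu esterification with 28 (PPh3, diisopropyl azodicarboxylate, toluene) would install the tiglate with inversion and give 30 directly.

## Further compounds

F1 | step 18 | S-ethyl (Z)-enethioate: 30 with the C4 iodine replaced by C(=O)SEt | C=C(COCc1ccc(OC)cc1)[C@@H]([C@H](O[Si](C)(C)C(C)(C)C)/C=C(/C)C(=O)SCC)[C@H](OC(=O)/C(C)=C/C)C[C@H](C)/C=C/[Sn](CCCC)(CCCC)CCCC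
F2 | step 21 | (3R)-allylic alcohol: 34 with the C3 ketone reduced | C=C(COCc1ccc(OC)cc1)[C@@H]1[C@H](OC(=O)/C(C)=C/C)C[C@H](C)[C@H](O[Si](CC)(CC)CC)C[C@@H](O)/C(C)=C\[C@H]1O[Si](C)(C)C(C)(C)C
F3 | step 21 | (3R,4S,5R)-4,5-epoxy-3-ol: 35 with C3 as the alcohol | C=C(COCc1ccc(OC)cc1)[C@@H]1[C@H](OC(=O)/C(C)=C/C)C[C@H](C)[C@H](O[Si](CC)(CC)CC)C[C@@H](O)[C@]2(C)O[C@@H]2[C@H]1O[Si](C)(C)C(C)(C)C
F4 | step 19 | (1S,2R)-1,2-epoxide of dienone 31 | C=C(COCc1ccc(OC)cc1)[C@@H]1[C@H](OC(=O)/C(C)=C/C)C[C@H](C)[C@@H]2O[C@H]2C(=O)/C(C)=C\[C@H]1O[Si](C)(C)C(C)(C)C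
F5 | step 15 | (2S,3S,4Z)-3-[(tert-butyldimethylsilyl)oxy]-5-iodo-2-{3-[(4-methoxybenzyl)oxy]prop-1-en-2-yl}hex-4-enal | O=C[C@@H](C(=C)COCc1ccc(OC)cc1)[C@H](O[Si](C)(C)C(C)(C)C)/C=C(/C)I
F6 | step 15 | C8 carbinol, both epimers at C5 (deca numbering) of alcohol 27 | C=C(COCc1ccc(OC)cc1)[C@@H]([C@H](O[Si](C)(C)C(C)(C)C)/C=C(/C)I)C(O)C[C@H](C)/C=C/[Sn](CCCC)(CCCC)CCCC
F7 | step 16 | (1E,3S,5S,6R,7S,8Z)-7-[(tert-butyldimethylsilyl)oxy]-9-iodo-6-{3-[(4-methoxybenzyl)oxy]prop-1-en-2-yl}-3-methyl-1-(tributylstannyl)deca-1,8-dien-5-ol | C=C(COCc1ccc(OC)cc1)[C@@H]([C@H](O[Si](C)(C)C(C)(C)C)/C=C(/C)I)[C@@H](O)C[C@H](C)/C=C/[Sn](CCCC)(CCCC)CCCC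
A1 | alternative 1 | trans-fused α-(diethoxyphosphoryl) lactone, both C11 epimers | CCOP(=O)(OCC)C1C(=O)O[C@H]2[C@H]1[C@H](OC(=O)/C(C)=C/C)C[C@H](C)[C@H](O[Si](C)(C)C(C)(C)C)CC(=O)[C@]1(C)O[C@H]21
A2 | alternative 2 | ten-membered (1E,4Z)-dien-6-one | COC(=O)C[C@@H]1[C@H](O[Si](C)(C)C(C)(C)C)C[C@H](C)/C=C/[C@@H](O[Si](CC)(CC)CC)/C(C)=C\C1=O
A3 | alternative 3 | ten-membered C8 ketone with C2=C3 methyl dienol ether | CC(C)(C)[Si](C)(C)O[C@H]2[C@H](CCO[Si](C)(C)C(C)(C)C)C(=O)C[C@H](C)[C@H](OCc1ccc(OC)cc1)/C=C(OC)/C(C)=C\2
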